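The decade is my unit here: every ratio goes in as its decimal logarithm, so a recipe becomes a sum.

common to all: substrate 0.10 M

| flask | first nucleophile | second nucleophile | remark | time |
|---|---|---|---|---|
| ash | 0.20 M | 0.15 M | run made earlier |  |
| alder | 0.28 M | 0.15 M | run made earlier |  |
| birch | 0.44 M | 0.15 M | run made earlier |  |
| larch | 0.20 M | 0.22 M | run made earlier |  |
| east | 0.200 M (fed, over 3.0 d) | 0.150 M | all else is in the flask from the start; the feed brings no volume worth counting | 15 d |
| south-west | 0.200 M | 0.150 M (fed, over 3.0 d) | all else is in the flask from the start; the feed brings no volume worth counting | 15 d |
| north-east | 0.200 M | 0.150 M | everything together at the start | 15 d |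
| north-west | 0.200 M | 0.150 M (fed, over 8.0 h) | all else is in the flask from the start; the feed brings no volume worth counting | 15 d |

- ash (time / d: target / %, other capture product / %): 0.625: 8.6, 47.4; 1.67: 12.1, 63.6; 4.00: 13.1, 65.8; 10.0: 11.8, 64.2
- alder (time / d: target / %, other capture product / %): 3.00: 14.2, 58.0; 6.00: 13.7, 58.7; 10.0: 12.4, 58.4; 12.0: 12.3, 58.5
- birch (time / d: target / %, other capture product / %): 1.04: 18.0, 41.2; 2.00: 20.2, 46.6; 5.00: 17.4, 46.3; 12.0: 16.5, 47.7
- larch (time / d: target / %, other capture product / %): 3.00: 8.7, 74.2; 6.00: 7.2, 74.2; 10.0: 8.5, 74.1; 12.0: 8.5, 75.3

(standard deviation of a reading: 1 percentage point)



- the flask with the highest share of target in target plus other capture product ("all alike" if they lie within 1.5 percentage points) (east / south-west / north-east / north-west / all alike)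
- share of target in target plus other capture product at the end, east
- share of target in target plus other capture product at the end, south-west
- share of target in target plus other capture product at the end, north-east
- share of target in target plus other capture product at the end, north-west

I take it that the substrate goes first order into something the two nucleophiles share, the first leading to target and the second to other capture product. So the logarithm of target over other capture product is that of a constant g plus that of R, the ratio c(first nucleophile)/c(second nucleophile) met while the substrate goes. I call g the capture constant: target per other capture product at unit R, a selectivity factor with the later fate of the target folded in.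

Each input carries weight one, so I ask what error each brings. In birch, one point of scatter moves g by 6.06% through the target reading but by 2.10% through the other capture product. Consumption of the nucleophiles matters too: in ash it lifts R from 1.33 to 1.54, or 0.0639 decades. The substrate lifetime τ enters my reckoning for the fed flasks.

The birch readings at 12.0 d, with mean concentrations, give g = 0.105, or −0.979 decades, and the ash readings at 0.625 d and 4.00 d give τ = 0.490 d. North-east, the ash recipe, then has a share of 13.9%. In south-west the feed of 3.0 d is longer than τ, so I take as the level of second nucleophile what one τ of feed brings in, 0.163 of its charge; R is then 8.16 and my estimate of the share is 46.1%. East, its mirror image, comes to 2.25% by the same estimate. North-west's feed of 8.0 h is shorter than τ, so I do not reckon it this way.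

The forecast names south-west, with 3.3% for east, 52% for south-west (from 45% to 59%), 14.3% for north-east and 20.5% for north-west; its south-west and east numbers stand above my estimates, and its ground is “withholding the second nucleophile during the substrate's short lifetime favours first capture”.

South-west gives 47.1%, above the 3.65% of east, the 13.6% of north-east and the 18.4% of north-west.

    substrate → intermediate (k = 0.00130 min⁻¹)
    first nucleophile + intermediate → target (k = 1.70 L mol⁻¹ min⁻¹)
    second nucleophile + intermediate → other capture product (k = 5.50 L mol⁻¹ min⁻¹)
    2 second nucleophile → self-condensation product (k = 3.30 × 10⁻⁴ L mol⁻¹ min⁻¹)
    target → over-reaction product (k = 3.50 × 10⁻⁵ min⁻¹)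
    target ⇌ isomer of the product (K = 1.50, k = 0.00480 min⁻¹)

At 15.0 d south-west holds 22.3% target beside 33.5% isomer of the product. Dividing its target-to-other ratio by g gives an R of 8.48. The neighbour flask, east with 0.060 M of second nucleophile, ends at a share of 17.3%, with 12.3% target and 58.9% other capture product, and the same division gives it an R of 1.99.

The runs come from a simulation with constants of no real substance; scatter was added.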